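**Retrosynthetic overview**
1. Target 33 comes from global desilylation of the hexasilyl pyran 32.
2. The pyran (O1, C2–C6) is the only ring of the target and is closed last, at O1–C2. C2 carries a para-oxygenated aryl group, so the benzylic C2–O bond of seco-1,5-diol 31 ionises reversibly to a quinone-methide-like cation, which the C6 hydroxyl captures.
3. 31 comes from unselective addition of ArMgBr to aldehyde 27 (C2), and 27 from opening of the γ-lactone 24. In 24 the lactone carbonyl is C2 and the ring oxygen is the C2' oxygen; this lactone is a temporary ring used only for stereocontrol.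
4. 24 comes from a one-pot 1,4-addition of (ArCH=CH)2CuLi to butenolide 10 and anti aldol trapping with aldehyde 18. This sets C1', C3 and C4; C2' and C6 arrive with 10 and 18.
5. 10 comes from (S)-epichlorohydrin and ArCH2CH2MgBr followed by thioacetate-dianion lactone annulation; 18 comes from Noyori hydrogenation of β-keto ester 15.

Key step: step 18

Remark: Ar = 4-(tert-butyldimethylsilyloxy)phenyl, TBS = tert-butyldimethylsilyl, TES = triethylsilyl; locants C2–C6, C1', C2' follow the pyran numbering of the target, and descriptors are those of the compound named.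
Remark: the C2 carbinol is carried as both epimers from step 16 on, and the C4 oxygen stays silylated through the ring closure and is freed with the other silyl ethers in the last step.
Remark: 19 and 28 are taken as purchased silyl ethers; 1 is sold as such and is also the HBr product of tyrosol.

**Route**

Step 1
Reactants: 1 4-(2-bromoethyl)phenol
Product: 2 [4-(2-bromoethyl)phenoxy](tert-butyl)dimethylsilane
Conditions: TBSCl, imidazole, CH2Cl2, 0 °C → rt
Reagents that add atoms: tert-butyldimethylsilyl chloride (CC(C)(C)[Si](C)(C)Cl)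
Why: Imidazole-promoted O-silylation of the phenol is fast, and the primary alkyl bromide should not react under these conditions.

Step 2
Reactants: 2 [4-(2-bromoethyl)phenoxy](tert-butyl)dimethylsilane; 3 (S)-epichlorohydrin
Product: 5 (2S)-5-Ar-1-chloropentan-2-ol, via arylethylmagnesium bromide 4 (not isolated)
Conditions: Mg, THF, rt; then 3, CuI (10 mol%), THF, −40 → −20 °C; aq NH4Cl
Reagents that add atoms: none
Why: Copper-catalysed Grignard opening of the epoxide at its unsubstituted carbon leaves the stereocentre of 3 untouched, and this centre becomes C2'.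

Step 3
Reactants: 5 (2S)-5-Ar-1-chloropentan-2-ol
Product: 6 (2S)-2-(3-Ar-propyl)oxirane
Conditions: NaH, THF, 0 °C → rt
Reagents that add atoms: none
Why: Williamson-type 3-exo-tet closure of the chlorohydrin alkoxide forms the new epoxide without breaking a bond at the stereocentre.

Step 4
Reactants: 6 (2S)-2-(3-Ar-propyl)oxirane
Product: 8 (5S)-5-(3-Ar-propyl)-3-(phenylsulfanyl)oxolan-2-one as a C3 epimer mixture, via hydroxy acid 7 (not isolated)
Conditions: PhSCH2CO2H, LiN(iPr)2 (2.1 equiv per acid), THF, 0 °C → rt; aq HCl; TsOH (cat.), PhMe, rt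
Reagents that add atoms: (phenylsulfanyl)acetic acid (OC(=O)CSc1ccccc1)
Why: The carboxylate dianion opens the terminal epoxide at CH2 (SN2) and acid-catalysed lactonisation follows, so C5 keeps the configuration of 6 and the C3 sulfide epimers converge in the next step.

Step 5
Reactants: 8 (5S)-5-(3-Ar-propyl)-3-(phenylsulfanyl)oxolan-2-one
Product: 10 (5S)-5-(3-Ar-propyl)furan-2(5H)-one, via sulfoxide 9 (not isolated)
Conditions: mCPBA (1.0 equiv), CH2Cl2, −78 °C; then PhMe, CaCO3, 110 °C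
Reagents that add atoms: none
Why: Sulfide oxidation and thermal syn elimination of the sulfoxide (sulfoxide pyrolysis) can only use the ring C4 hydrogens and should therefore give the conjugated butenolide with C5 intact.

Step 6
Reactants: 11 3-(4-hydroxyphenyl)propanoic acid
Product: 13 3-Ar-propanoic acid, via silyl ester 12 (not isolated)
Conditions: TBSCl (2.3 equiv), imidazole, DMF, rt; then AcOH, THF, H2O, rt
Reagents that add atoms: tert-butyldimethylsilyl chloride (CC(C)(C)[Si](C)(C)Cl)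
Why: Silylation of phenol and acid followed by selective hydrolysis of the much more labile silyl ester should leave only the aryl silyl ether.

Step 7
Reactants: 13 3-Ar-propanoic acid
Product: 15 methyl 5-Ar-3-oxopentanoate, via acyl Meldrum acid 14 (not isolated)
Conditions: Meldrum's acid, DCC, DMAP, CH2Cl2, 0 °C → rt; then MeOH, 65 °C
Reagents that add atoms: Meldrum's acid (CC1(C)OC(=O)CC(=O)O1); methanol (CO)
Why: Carbodiimide-mediated C-acylation of Meldrum's acid and methanolysis through the acyl ketene (Meldrum's acid homologation) give the β-keto ester with loss of acetone and CO2.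

Step 8
Reactants: 15 methyl 5-Ar-3-oxopentanoate
Product: 16 methyl (3S)-5-Ar-3-hydroxypentanoate
Conditions: H2 (50 atm), RuCl2[(S)-BINAP] (0.5 mol%), MeOH, 50 °C
Reagents that add atoms: none
Why: Noyori asymmetric hydrogenation of the β-keto ester through the ester-chelated ruthenium hydride should set the future C6 as S with the (S)-BINAP ligand.

Step 9
Reactants: 16 methyl (3S)-5-Ar-3-hydroxypentanoate
Product: 17 methyl (3S)-5-Ar-3-(triethylsilyloxy)pentanoate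
Conditions: TESCl, imidazole, CH2Cl2, 0 °C → rt
Reagents that add atoms: triethylsilyl chloride (CC[Si](CC)(CC)Cl)
Why: Silyl ether formation at the secondary alcohol installs a group that can later be removed in the presence of the TBS ethers.

Step 10
Reactants: 17 methyl (3S)-5-Ar-3-(triethylsilyloxy)pentanoate
Product: 18 (3S)-5-Ar-3-(triethylsilyloxy)pentanal
Conditions: iBu2AlH (1.1 equiv), CH2Cl2, −78 °C; MeOH, aq KNaC4H4O6
Reagents that add atoms: none
Why: Partial ester reduction at low temperature stops at the aldehyde because the tetrahedral aluminium hemiacetal survives until work-up.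

Step 11
Reactants: 19 4-(tert-butyldimethylsilyloxy)benzaldehyde
Product: 20 (E)-1-Ar-2-iodoethene
Conditions: CrCl2 (6 equiv), CHI3 (2 equiv), THF, 0 °C → rt
Reagents that add atoms: iodoform (IC(I)I)
Why: Takai olefination of the aromatic aldehyde through the geminal dichromium species should give the (E)-vinyl iodide.

Step 12
Reactants: 20 (E)-1-Ar-2-iodoethene; 10 (5S)-5-(3-Ar-propyl)furan-2(5H)-one; 18 (3S)-5-Ar-3-(triethylsilyloxy)pentanal
Product: 24 (3S,4R,5S)-3-[(1S,3S)-5-Ar-1-hydroxy-3-(triethylsilyloxy)pentyl]-4-[(E)-2-Ar-ethenyl]-5-(3-Ar-propyl)oxolan-2-one, via vinyllithium 21 (not isolated), via lithium divinylcuprate 22 (not isolated), via lithium enolate 23 (not isolated)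
Conditions: 20 (2.2 equiv), t-BuLi (4.4 equiv), Et2O, −78 °C; CuI (1.1 equiv), THF, −78 → −40 °C; 10, −78 °C; 18 (1.3 equiv), −78 °C; aq NH4Cl
Reagents that add atoms: none
Why: Gilman cuprate 1,4-addition occurs anti to the C5 substituent of the butenolide (sets C1'), the ring enolate is trapped in an aldol reaction on the face anti to the new styryl group (sets C3), and the ring-locked E enolate reacts through a Zimmerman–Traxler chair to give the anti aldol (sets C4).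

Step 13
Reactants: 24 (3S,4R,5S)-3-[(1S,3S)-5-Ar-1-hydroxy-3-(triethylsilyloxy)pentyl]-4-[(E)-2-Ar-ethenyl]-5-(3-Ar-propyl)oxolan-2-one
Product: 25 (2S,3S,5S)-7-Ar-3-hydroxy-2-[(1E,3R,4S)-1,7-di-Ar-4-hydroxyhept-1-en-3-yl]-N-methoxy-N-methyl-5-(triethylsilyloxy)heptanamide
Conditions: MeNHOMe·HCl, AlMe3, CH2Cl2, 0 °C → rt; aq KNaC4H4O6; crude used at once
Reagents that add atoms: N,O-dimethylhydroxylamine hydrochloride (CNOC.Cl)
Why: Weinreb aminolysis of the lactone with the aluminium amide frees the C2' hydroxyl and turns C2 into an amide that can be reduced to the aldehyde without touching C3.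

Step 14
Reactants: 25 (2S,3S,5S)-7-Ar-3-hydroxy-2-[(1E,3R,4S)-1,7-di-Ar-4-hydroxyhept-1-en-3-yl]-N-methoxy-N-methyl-5-(triethylsilyloxy)heptanamide
Product: 26 (2S,3S,5S)-7-Ar-3-(TBSO)-2-[(1E,3R,4S)-1,7-di-Ar-4-(TBSO)hept-1-en-3-yl]-N-methoxy-N-methyl-5-(triethylsilyloxy)heptanamide
Conditions: TBSOTf (3 equiv), 2,6-lutidine, CH2Cl2, −78 → 0 °C
Reagents that add atoms: tert-butyldimethylsilyl triflate (CC(C)(C)[Si](C)(C)OS(=O)(=O)C(F)(F)F)
Why: Silyl triflate silylation (silyl ether formation) caps both secondary hydroxyls, including the hindered C4 one, and removes the risk of relactonisation.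

Step 15
Reactants: 26 (2S,3S,5S)-7-Ar-3-(TBSO)-2-[(1E,3R,4S)-1,7-di-Ar-4-(TBSO)hept-1-en-3-yl]-N-methoxy-N-methyl-5-(triethylsilyloxy)heptanamide
Product: 27 (2S,3S,5S)-7-Ar-3-(TBSO)-2-[(1E,3R,4S)-1,7-di-Ar-4-(TBSO)hept-1-en-3-yl]-5-(triethylsilyloxy)heptanal
Conditions: iBu2AlH, THF, −78 °C; aq KNaC4H4O6; crude used at once
Reagents that add atoms: none
Why: Weinreb amide reduction with iBu2AlH stops at the aldehyde through the chelated tetrahedral intermediate.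

Step 16
Reactants: 27 (2S,3S,5S)-7-Ar-3-(TBSO)-2-[(1E,3R,4S)-1,7-di-Ar-4-(TBSO)hept-1-en-3-yl]-5-(triethylsilyloxy)heptanal; 28 (4-bromophenoxy)(tert-butyl)dimethylsilane
Product: 30 (2R,3S,5S)-1,7-di-Ar-3-(TBSO)-2-[(1E,3R,4S)-1,7-di-Ar-4-(TBSO)hept-1-en-3-yl]-5-(triethylsilyloxy)heptan-1-ol as both C1 epimers, via arylmagnesium bromide 29 (not isolated)
Conditions: 28, Mg, THF, rt; then 27, THF, −78 → 0 °C; aq NH4Cl
Reagents that add atoms: none
Why: Grignard addition to the aldehyde creates the C2 carbinol as both epimers, which is acceptable because the later ring closure is stereoconvergent.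

Step 17
Reactants: 30 (2R,3S,5S)-1,7-di-Ar-3-(TBSO)-2-[(1E,3R,4S)-1,7-di-Ar-4-(TBSO)hept-1-en-3-yl]-5-(triethylsilyloxy)heptan-1-ol
Product: 31 (2R,3S,5S)-1,7-di-Ar-3-(TBSO)-2-[(1E,3R,4S)-1,7-di-Ar-4-(TBSO)hept-1-en-3-yl]heptane-1,5-diol as both C1 epimers
Conditions: HF·pyridine, pyridine, THF, 0 °C
Reagents that add atoms: none
Why: Selective desilylation with buffered HF·pyridine should cleave the TES ether much faster than the secondary and aryl TBS ethers and so free the C6 hydroxyl.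

Step 18
Reactants: 31 (2R,3S,5S)-1,7-di-Ar-3-(TBSO)-2-[(1E,3R,4S)-1,7-di-Ar-4-(TBSO)hept-1-en-3-yl]heptane-1,5-diol
Product: 32 (2S,3R,4S,6S)-2-Ar-6-(2-Ar-ethyl)-4-(TBSO)-3-[(1E,3R,4S)-1,7-di-Ar-4-(TBSO)hept-1-en-3-yl]oxane
Conditions: Re2O7 (5 mol%), CH2Cl2, rt
Reagents that add atoms: none
Why: Re2O7 converts the benzylic C2 hydroxyl into a perrhenate ester that ionises to a cation delocalised onto the para silyloxy oxygen (quinone-methide-like), and the C6 hydroxyl captures it to form the O1–C2 bond. The closest known reaction type is the Re2O7- or acid-catalysed dehydrative cyclisation of 1-aryl-1,5-diols to 2,6-cis-2-aryltetrahydropyrans. The pyran closes in a 6-exo-trig mode on the exocyclic C2–aryl π system through a chair in which the aryl group, the C3 branch and the C6 arylethyl chain are equatorial. C2 is the only new stereocentre and is set under thermodynamic control, because closure is reversible through the same cation; both C2 epimers of 31 and any 2,6-trans pyran should drain to the 2,6-cis, 2,3-trans isomer, which also avoids a 1,3-diaxial clash between the aryl group and the axial C4 silyloxy group. The step needs one ionisation site and one nucleophile: C2 is the only carbinol that can ionise, and the C4 and C2' oxygens are silylated, so neither an oxetane nor a tetrahydrofuran can form.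

Step 19
Reactants: 32 (2S,3R,4S,6S)-2-Ar-6-(2-Ar-ethyl)-4-(TBSO)-3-[(1E,3R,4S)-1,7-di-Ar-4-(TBSO)hept-1-en-3-yl]oxane
Product: 33 (2S,3S,4S,6S)-3-[(1E,3R,4S)-4-hydroxy-1,7-bis(4-hydroxyphenyl)hept-1-en-3-yl]-2-(4-hydroxyphenyl)-6-[2-(4-hydroxyphenyl)ethyl]oxan-4-ol
Conditions: Bu4NF, AcOH (1:1, excess), THF, rt → 40 °C, under argon
Reagents that add atoms: none
Why: Fluoride-mediated global desilylation buffered with acetic acid should remove the four aryl and two alkyl silyl ethers without base-induced opening of the para-hydroxybenzylic ether.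

**Compound list**
1 | 4-(2-bromoethyl)phenol | Oc1ccc(CCBr)cc1 | starting material
2 | [4-(2-bromoethyl)phenoxy](tert-butyl)dimethylsilane | CC(C)(C)[Si](C)(C)Oc1ccc(CCBr)cc1 | intermediate
3 | (S)-epichlorohydrin | ClC[C@@H]1CO1 | starting material
4 | (2-Ar-ethyl)magnesium bromide | CC(C)(C)[Si](C)(C)Oc1ccc(CC[Mg]Br)cc1 | intermediate (not isolated)
5 | (2S)-5-Ar-1-chloropentan-2-ol | ClC[C@@H](O)CCCc1ccc(O[Si](C)(C)C(C)(C)C)cc1 | intermediate
6 | (2S)-2-(3-Ar-propyl)oxirane | C1O[C@H]1CCCc1ccc(O[Si](C)(C)C(C)(C)C)cc1 | intermediate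
7 | (4S)-7-Ar-4-hydroxy-2-(phenylsulfanyl)heptanoic acid, C2 epimers | OC(=O)C(Sc1ccccc1)C[C@@H](O)CCCc1ccc(O[Si](C)(C)C(C)(C)C)cc1 | intermediate (not isolated)
8 | (5S)-5-(3-Ar-propyl)-3-(phenylsulfanyl)oxolan-2-one, C3 epimers | O=C1C(Sc2ccccc2)C[C@H](CCCc2ccc(O[Si](C)(C)C(C)(C)C)cc2)O1 | intermediate
9 | (5S)-5-(3-Ar-propyl)-3-(phenylsulfinyl)oxolan-2-one | O=C1C(S(=O)c2ccccc2)C[C@H](CCCc2ccc(O[Si](C)(C)C(C)(C)C)cc2)O1 | intermediate (not isolated)
10 | (5S)-5-(3-Ar-propyl)furan-2(5H)-one | O=C1C=C[C@H](CCCc2ccc(O[Si](C)(C)C(C)(C)C)cc2)O1 | intermediate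
11 | 3-(4-hydroxyphenyl)propanoic acid | OC(=O)CCc1ccc(O)cc1 | starting material
12 | tert-butyldimethylsilyl 3-Ar-propanoate | CC(C)(C)[Si](C)(C)OC(=O)CCc1ccc(O[Si](C)(C)C(C)(C)C)cc1 | intermediate (not isolated)
13 | 3-Ar-propanoic acid | OC(=O)CCc1ccc(O[Si](C)(C)C(C)(C)C)cc1 | intermediate
14 | 5-(3-Ar-propanoyl)-2,2-dimethyl-1,3-dioxane-4,6-dione | CC1(C)OC(=O)C(C(=O)CCc2ccc(O[Si](C)(C)C(C)(C)C)cc2)C(=O)O1 | intermediate (not isolated)
15 | methyl 5-Ar-3-oxopentanoate | COC(=O)CC(=O)CCc1ccc(O[Si](C)(C)C(C)(C)C)cc1 | intermediate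
16 | methyl (3S)-5-Ar-3-hydroxypentanoate | COC(=O)C[C@@H](O)CCc1ccc(O[Si](C)(C)C(C)(C)C)cc1 | intermediate
17 | methyl (3S)-5-Ar-3-(triethylsilyloxy)pentanoate | COC(=O)C[C@@H](O[Si](CC)(CC)CC)CCc1ccc(O[Si](C)(C)C(C)(C)C)cc1 | intermediate
18 | (3S)-5-Ar-3-(triethylsilyloxy)pentanal | O=CC[C@@H](O[Si](CC)(CC)CC)CCc1ccc(O[Si](C)(C)C(C)(C)C)cc1 | intermediate
19 | 4-(tert-butyldimethylsilyloxy)benzaldehyde | O=Cc1ccc(O[Si](C)(C)C(C)(C)C)cc1 | starting material
20 | (E)-1-Ar-2-iodoethene | I/C=C/c1ccc(O[Si](C)(C)C(C)(C)C)cc1 | intermediate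
21 | (E)-2-Ar-ethenyllithium | [Li]/C=C/c1ccc(O[Si](C)(C)C(C)(C)C)cc1 | intermediate (not isolated)
22 | lithium bis[(E)-2-Ar-ethenyl]cuprate | [Li+].CC(C)(C)[Si](C)(C)Oc1ccc(/C=C/[Cu-]/C=C/c2ccc(O[Si](C)(C)C(C)(C)C)cc2)cc1 | intermediate (not isolated)
23 | lithium enolate of (5S)-trans-4-[(E)-2-Ar-ethenyl]-5-(3-Ar-propyl)oxolan-2-one | [Li]OC1=C[C@@H](/C=C/c2ccc(O[Si](C)(C)C(C)(C)C)cc2)[C@H](CCCc2ccc(O[Si](C)(C)C(C)(C)C)cc2)O1 | intermediate (not isolated)
24 | (3S,4R,5S)-3-[(1S,3S)-5-Ar-1-hydroxy-3-(triethylsilyloxy)pentyl]-4-[(E)-2-Ar-ethenyl]-5-(3-Ar-propyl)oxolan-2-one | O=C1[C@H]([C@@H](O)C[C@@H](O[Si](CC)(CC)CC)CCc2ccc(O[Si](C)(C)C(C)(C)C)cc2)[C@@H](/C=C/c2ccc(O[Si](C)(C)C(C)(C)C)cc2)[C@H](CCCc2ccc(O[Si](C)(C)C(C)(C)C)cc2)O1 | intermediate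
25 | (2S,3S,5S)-7-Ar-3-hydroxy-2-[(1E,3R,4S)-1,7-di-Ar-4-hydroxyhept-1-en-3-yl]-N-methoxy-N-methyl-5-(triethylsilyloxy)heptanamide | CON(C)C(=O)[C@H]([C@@H](O)C[C@@H](O[Si](CC)(CC)CC)CCc1ccc(O[Si](C)(C)C(C)(C)C)cc1)[C@@H](/C=C/c1ccc(O[Si](C)(C)C(C)(C)C)cc1)[C@@H](O)CCCc1ccc(O[Si](C)(C)C(C)(C)C)cc1 | intermediate
26 | (2S,3S,5S)-7-Ar-3-(TBSO)-2-[(1E,3R,4S)-1,7-di-Ar-4-(TBSO)hept-1-en-3-yl]-N-methoxy-N-methyl-5-(triethylsilyloxy)heptanamide | CON(C)C(=O)[C@H]([C@@H](O[Si](C)(C)C(C)(C)C)C[C@@H](O[Si](CC)(CC)CC)CCc1ccc(O[Si](C)(C)C(C)(C)C)cc1)[C@@H](/C=C/c1ccc(O[Si](C)(C)C(C)(C)C)cc1)[C@@H](O[Si](C)(C)C(C)(C)C)CCCc1ccc(O[Si](C)(C)C(C)(C)C)cc1 | intermediate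
27 | (2S,3S,5S)-7-Ar-3-(TBSO)-2-[(1E,3R,4S)-1,7-di-Ar-4-(TBSO)hept-1-en-3-yl]-5-(triethylsilyloxy)heptanal | O=C[C@H]([C@@H](O[Si](C)(C)C(C)(C)C)C[C@@H](O[Si](CC)(CC)CC)CCc1ccc(O[Si](C)(C)C(C)(C)C)cc1)[C@@H](/C=C/c1ccc(O[Si](C)(C)C(C)(C)C)cc1)[C@@H](O[Si](C)(C)C(C)(C)C)CCCc1ccc(O[Si](C)(C)C(C)(C)C)cc1 | intermediate
28 | (4-bromophenoxy)(tert-butyl)dimethylsilane | CC(C)(C)[Si](C)(C)Oc1ccc(Br)cc1 | starting material
29 | [4-(tert-butyldimethylsilyloxy)phenyl]magnesium bromide | CC(C)(C)[Si](C)(C)Oc1ccc([Mg]Br)cc1 | intermediate (not isolated)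
30 | (2R,3S,5S)-1,7-di-Ar-3-(TBSO)-2-[(1E,3R,4S)-1,7-di-Ar-4-(TBSO)hept-1-en-3-yl]-5-(triethylsilyloxy)heptan-1-ol, both C1 epimers | OC(c1ccc(O[Si](C)(C)C(C)(C)C)cc1)[C@H]([C@@H](O[Si](C)(C)C(C)(C)C)C[C@@H](O[Si](CC)(CC)CC)CCc1ccc(O[Si](C)(C)C(C)(C)C)cc1)[C@@H](/C=C/c1ccc(O[Si](C)(C)C(C)(C)C)cc1)[C@@H](O[Si](C)(C)C(C)(C)C)CCCc1ccc(O[Si](C)(C)C(C)(C)C)cc1 | intermediate
31 | (2R,3S,5S)-1,7-di-Ar-3-(TBSO)-2-[(1E,3R,4S)-1,7-di-Ar-4-(TBSO)hept-1-en-3-yl]heptane-1,5-diol, both C1 epimers (seco-diol, key-step precursor) | OC(c1ccc(O[Si](C)(C)C(C)(C)C)cc1)[C@H]([C@@H](O[Si](C)(C)C(C)(C)C)C[C@@H](O)CCc1ccc(O[Si](C)(C)C(C)(C)C)cc1)[C@@H](/C=C/c1ccc(O[Si](C)(C)C(C)(C)C)cc1)[C@@H](O[Si](C)(C)C(C)(C)C)CCCc1ccc(O[Si](C)(C)C(C)(C)C)cc1 | intermediate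
32 | (2S,3R,4S,6S)-2-Ar-6-(2-Ar-ethyl)-4-(TBSO)-3-[(1E,3R,4S)-1,7-di-Ar-4-(TBSO)hept-1-en-3-yl]oxane (key-step product) | CC(C)(C)[Si](C)(C)Oc1ccc(/C=C/[C@H]([C@@H]2[C@@H](c3ccc(O[Si](C)(C)C(C)(C)C)cc3)O[C@@H](CCc3ccc(O[Si](C)(C)C(C)(C)C)cc3)C[C@@H]2O[Si](C)(C)C(C)(C)C)[C@@H](O[Si](C)(C)C(C)(C)C)CCCc2ccc(O[Si](C)(C)C(C)(C)C)cc2)cc1 | intermediate
33 | (2S,3S,4S,6S)-3-[(1E,3R,4S)-4-hydroxy-1,7-bis(4-hydroxyphenyl)hept-1-en-3-yl]-2-(4-hydroxyphenyl)-6-[2-(4-hydroxyphenyl)ethyl]oxan-4-ol | Oc1ccc(/C=C/[C@H]([C@@H]2[C@@H](c3ccc(O)cc3)O[C@@H](CCc3ccc(O)cc3)C[C@@H]2O)[C@@H](O)CCCc2ccc(O)cc2)cc1 | target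

**Totals and risks**
Total step count: 19. Longest linear sequence: 13 steps (steps 1–5 and 12–19, from 1; the branch from 11 is equally long).

Steps most likely to fail:

1. Step 12. The aldol trapping may show poor simple diastereoselection at C4, or the copper-bound enolate may add slowly and equilibrate by retro-aldol reaction. The fallback sets out from 24 obtained as a C4 epimer mixture and returns to 24, and it sets C4 by 1,3-induction from C6 instead of by the aldol. Dess–Martin oxidation should give β-keto lactone F1, in which C3 settles trans to the styryl group. HF·pyridine should then remove the TES group to give δ-hydroxy β-keto lactone F2. Narasaka–Prasad reduction (Et2BOMe, NaBH4, THF/MeOH, −78 °C) should set C4 syn to C6 and give diol lactone F3. Selective silylation of the less hindered C6 hydroxyl (TESCl, imidazole, CH2Cl2, −40 °C) returns 24.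

2. Step 18. The cation may lose the C3 proton to give a styrene, adventitious perrhenic acid may cleave silyl ethers, or equilibration to the 2,6-cis isomer may stay incomplete. The fallback sets out from 31 and returns at 32, and it closes the same O1–C2 bond by oxocarbenium reduction. MnO2 should oxidise only the benzylic alcohol to δ-hydroxy aryl ketone F4. Reductive etherification (Et3SiH, BF3·OEt2, CH2Cl2, −78 °C) should then reduce the cyclic oxocarbenium ion by axial hydride delivery to the same 2,6-cis pyran 32.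

3. Step 13. The γ-hydroxy amide may close back to the lactone before or during silylation, or the hindered lactone may open slowly. The fallback sets out from 24 and returns at 30, and it puts the aryl group directly on the lactone carbonyl. TBSOTf and 2,6-lutidine should give lactone C4 silyl ether F5. 4-(tert-Butyldimethylsilyloxy)phenyllithium F6 (from 28 and n-BuLi, THF, −78 °C) should add once to the lactone carbonyl and give, after quench, γ-hydroxy aryl ketone F7. Silylation of the C2' hydroxyl (TBSOTf, 2,6-lutidine, −78 °C) should give silylated ketone F8, and NaBH4 reduction should give 30 as the C2 epimer mixture.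

**Further compounds**
F1 | step 12 | (3S,4R,5S)-3-[(3S)-5-Ar-3-(triethylsilyloxy)pentanoyl]-4-[(E)-2-Ar-ethenyl]-5-(3-Ar-propyl)oxolan-2-one | O=C1[C@H](C(=O)C[C@@H](O[Si](CC)(CC)CC)CCc2ccc(O[Si](C)(C)C(C)(C)C)cc2)[C@@H](/C=C/c2ccc(O[Si](C)(C)C(C)(C)C)cc2)[C@H](CCCc2ccc(O[Si](C)(C)C(C)(C)C)cc2)O1
F2 | step 12 | (3S,4R,5S)-3-[(3S)-5-Ar-3-hydroxypentanoyl]-4-[(E)-2-Ar-ethenyl]-5-(3-Ar-propyl)oxolan-2-one | O=C1[C@H](C(=O)C[C@@H](O)CCc2ccc(O[Si](C)(C)C(C)(C)C)cc2)[C@@H](/C=C/c2ccc(O[Si](C)(C)C(C)(C)C)cc2)[C@H](CCCc2ccc(O[Si](C)(C)C(C)(C)C)cc2)O1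
F3 | step 12 | (3S,4R,5S)-3-[(1S,3S)-5-Ar-1,3-dihydroxypentyl]-4-[(E)-2-Ar-ethenyl]-5-(3-Ar-propyl)oxolan-2-one | O=C1[C@H]([C@@H](O)C[C@@H](O)CCc2ccc(O[Si](C)(C)C(C)(C)C)cc2)[C@@H](/C=C/c2ccc(O[Si](C)(C)C(C)(C)C)cc2)[C@H](CCCc2ccc(O[Si](C)(C)C(C)(C)C)cc2)O1
F4 | step 18 | (2S,3S,5S)-1,7-di-Ar-5-hydroxy-3-(TBSO)-2-[(1E,3R,4S)-1,7-di-Ar-4-(TBSO)hept-1-en-3-yl]heptan-1-one | O=C(c1ccc(O[Si](C)(C)C(C)(C)C)cc1)[C@H]([C@@H](O[Si](C)(C)C(C)(C)C)C[C@@H](O)CCc1ccc(O[Si](C)(C)C(C)(C)C)cc1)[C@@H](/C=C/c1ccc(O[Si](C)(C)C(C)(C)C)cc1)[C@@H](O[Si](C)(C)C(C)(C)C)CCCc1ccc(O[Si](C)(C)C(C)(C)C)cc1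
F5 | step 13 | (3S,4R,5S)-3-[(1S,3S)-5-Ar-1-(TBSO)-3-(triethylsilyloxy)pentyl]-4-[(E)-2-Ar-ethenyl]-5-(3-Ar-propyl)oxolan-2-one | O=C1[C@H]([C@@H](O[Si](C)(C)C(C)(C)C)C[C@@H](O[Si](CC)(CC)CC)CCc2ccc(O[Si](C)(C)C(C)(C)C)cc2)[C@@H](/C=C/c2ccc(O[Si](C)(C)C(C)(C)C)cc2)[C@H](CCCc2ccc(O[Si](C)(C)C(C)(C)C)cc2)O1
F6 | step 13 | 4-(tert-butyldimethylsilyloxy)phenyllithium | [Li]c1ccc(O[Si](C)(C)C(C)(C)C)cc1
F7 | step 13 | (2S,3S,5S)-1,7-di-Ar-3-(TBSO)-2-[(1E,3R,4S)-1,7-di-Ar-4-hydroxyhept-1-en-3-yl]-5-(triethylsilyloxy)heptan-1-one | O=C(c1ccc(O[Si](C)(C)C(C)(C)C)cc1)[C@H]([C@@H](O[Si](C)(C)C(C)(C)C)C[C@@H](O[Si](CC)(CC)CC)CCc1ccc(O[Si](C)(C)C(C)(C)C)cc1)[C@@H](/C=C/c1ccc(O[Si](C)(C)C(C)(C)C)cc1)[C@@H](O)CCCc1ccc(O[Si](C)(C)C(C)(C)C)cc1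
F8 | step 13 | (2S,3S,5S)-1,7-di-Ar-3-(TBSO)-2-[(1E,3R,4S)-1,7-di-Ar-4-(TBSO)hept-1-en-3-yl]-5-(triethylsilyloxy)heptan-1-one | O=C(c1ccc(O[Si](C)(C)C(C)(C)C)cc1)[C@H]([C@@H](O[Si](C)(C)C(C)(C)C)C[C@@H](O[Si](CC)(CC)CC)CCc1ccc(O[Si](C)(C)C(C)(C)C)cc1)[C@@H](/C=C/c1ccc(O[Si](C)(C)C(C)(C)C)cc1)[C@@H](O[Si](C)(C)C(C)(C)C)CCCc1ccc(O[Si](C)(C)C(C)(C)C)cc1
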